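(The earlier runs and the new flask stem from a simulated flask for an exercise, noise included.)

**The race.** The target climbs at once and then stands still in both earlier runs, so its final amount is the outcome of a short race for the starting material.

| flask | starting material | coupling partner | second substrate | remark | time |
|---|---|---|---|---|---|
| elm | 50 mM | 0.60 equiv | 1 equiv | run made earlier |  |
| alder | 33 mM | 0.60 equiv | 2 equiv | run made earlier |  |
| north | 33 mM | 0.600 equiv | 1.00 equiv |  | 4.0 min |
| south | 33 mM | 0.900 equiv | 1.00 equiv |  | 4.0 min |

| run | time / min | target / % | starting material / % |
|---|---|---|---|
| elm | 0.417 | 9.7 | 2.6 |
| elm | 0.833 | 9.5 | 0.7 |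
| elm | 1.33 | 10.5 | 1.1 |
| elm | 1.50 | 11.2 | 0 |
| elm | 2.00 | 9.6 | 0.2 |
| elm | 2.50 | 11.6 | 0.1 |
| alder | 0.200 | 6.6 | 11.6 |
| alder | 0.333 | 7.4 | 6.8 |
| alder | 0.500 | 8.4 | 3.5 |
| alder | 0.833 | 10.3 | 1.5 |
| alder | 1.33 | 9.7 | 0.4 |
| alder | 2.50 | 9.9 | 0.7 |

(standard deviation of a reading: 0.5 percentage points)

- which of the two there is more of at the end, north (cross product / target)
- which of the two there is more of at the end, south (cross product / target)
- amount of target at the end, in percent of the starting material charged, north
- amount of target at the end, in percent of the starting material charged, south

**Fastest rung.** In alder, 11.6% of the starting material remains at 0.200 min and 3.5% at 0.500 min. A first-order constant read from these falls from 10.8 min⁻¹ to 6.70 min⁻¹, so the loss is steeper than first order. Read as second order, the first reading gives a half-life of 0.0262 min.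

**Slower rungs.** From 1.50 min in elm and 0.833 min in alder the target shows no steady climb, averaging 10.8% in elm and 9.97% in alder over those readings, or 10.4% together. North and south run 4.0 min, which is far longer than that half-life, so I expect both to finish the race.

**Partner balance.** The coupling partner is charged short, yet the starting material falls to 0.1% in elm, which makes it the limiting reagent there. Of the 0.60 equiv charged, the target takes 17.3%; this share of the charged partner ending as target is my yardstick. If the target's rate goes as [starting material][coupling partner] and the loss as [starting material] squared, their ratio at the start follows the equivalents of partner, whatever the concentration. Holding the share fixed, I reckon 10.4% for north and 15.6% for south. Elm and alder differ in both concentration and second substrate, and their averages differ by 0.83 percentage points, so I take the second substrate's channel as weak and expect more target than cross product in north and south.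

**The forecast.** It gives 10.2% for north and 6.5% for south, with cross product ahead in north and cross product in south. Its ground for south: “target formation picks up late, perhaps as partner runs out”. My reckoning differs on south and on which product leads.

**The result.** North gives 11.0% target against 3.72% cross product; south gives 15.1% against 3.35%. South ends with 0.00918% of its starting material and 63% of its partner. Its target took 16.8% of the partner charged, beside the 17.3% read from the earlier runs.

    2 starting material → homo dimer (k = 7.57 M⁻¹ s⁻¹)
    second substrate + coupling partner → second product (k = 0.0409 M⁻¹ s⁻¹)
    second substrate → decomposition product (k = 2.44 × 10⁻⁵ s⁻¹)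
    starting material + coupling partner → target (k = 0.996 M⁻¹ s⁻¹)
    starting material + second substrate → cross product (k = 0.184 M⁻¹ s⁻¹)

**Second flask.** A neighbour of south is charged with 0.250 equiv of second substrate, and its partner charge is unchanged, so the share gives 15.6% again. The computed flask gives 15.9%.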